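## Analysis of the target

Cryptomerin A (22) is a biflavone of the hinokiflavone type. An apigenin unit (benzo ring A and pyranone ring C, unprimed atoms; para-phenylene ring B, primed atoms) is joined through the oxygen on C4' to C6'' of an acacetin unit (benzo ring D and pyranone ring E, double-primed atoms; 4-methoxyphenyl ring F, triple-primed atoms). The molecule has no stereocentre, so every selectivity question concerns position or chemoselectivity among oxygen functions. It carries four free phenols, two of them (on C5 and C5'') hydrogen-bonded to the chromone carbonyls, and one methyl ether on ring F that must survive while every other oxygen ends free. Both chromone enones can be opened at C2 or C2'' by hot hydroxide, and the phloroglucinol-type rings A and D are easily attacked by carbon electrophiles at C6, C8 and C8''. The difficulty is the diaryl ether: its oxygen sits on C6'', between the oxygenated carbons C5'' and C7'', where coupling of a phenol or a halide is slow, and C6'' must be told apart from C8''. The strategy rests on two facts about ring D. C5'', C6'' and C7'' bear oxygen in a row, and the C4a''=C8a'' bond is at the same time the enol-ether double bond of pyranone ring E. The four carbons C5''–C8'' therefore map onto a 1,1,2,3-tetraoxygenated butadiene, and C4a''=C8a'' onto the C=C bond of a 4-pyranone that already is ring E with ring F attached.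

## Retrosynthetic reasoning

22 is traced back to its tetrabenzyl ether 21 by cutting four O–CH2Ph bonds. Benzyl is chosen because a boron Lewis acid at low temperature, or hydrogenolysis, removes it without touching the methyl ether of ring F. A methyl or silyl mask would either be indistinguishable from that ether or would not survive the base and acid steps that build ring C.

Ring C of 21 is opened at O1–C2 and then at C2–C3. This gives the 1,3-diketone 20, which comes from the aryl ester 19 by intramolecular acyl transfer, and 19 comes from acid 16 and the hydroxyacetophenone 18. The cut is made here because the apigenin half is the conventional part of the molecule. Ring A derives from the symmetric ketone 17, so no positional problem arises, and C2 is the carboxyl carbon of ring B, a handle that can be carried from the first step. The forward sequence must esterify, rearrange and cyclodehydrate without opening ring E.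

Acid 16 is the saponified, benzylated form of the diphenol ester 14. These two functional-group changes only prepare the product of the ring-forming step for the end game.

Ring D of 14 is cut at C4a''–C5'' and C8''–C8a''. This gives diene 5, which carries C5''–C8'' with all three oxygens and the complete ring B ester, and sulfinylpyranone 11, which is ring E with ring F in place. It is the most simplifying cut available. It removes a fully substituted benzene ring, leaves two small partners, and makes the question of C6'' versus C8'' one of cycloaddition orientation. The forward reaction has to join the CH2 terminus of 5 to C8a'' and the ketene-acetal carbon to C4a'', then aromatise by losing the sulfinyl group, methanol and the silyl groups.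

Diene 5 goes back through the mono-silyl enol ether 4 to the β-keto ester 3, and 3 is cut at the bond between the phenol oxygen and the α-carbon, giving phenol 1 and chloride 2. The hindered ether oxygen is thus introduced by alkylation of an unhindered phenol at an sp3 carbon, and C6'' becomes an aromatic carbon only later.

Sulfoxide 11 comes from sulfide 10 by oxidation at sulfur. Pyranone 10 is opened at the ring oxygen–CH bond to the diketo enaminone 9, which is cut between the aroyl carbon and the methylene into enaminone 7 and acid chloride 8. 7 is the aminomethylene derivative of ketone 6. The one-carbon unit is placed on the sulfur-bearing carbon of 6 first, because the same reaction on a preformed 1-aryl-1,3-diketone would go to the doubly activated central methylene and give the wrong connectivity.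

The hydroxyacetophenone 18 is the product of twofold benzylation of 17. The hydroxyl that stays hydrogen-bonded to the acetyl group is left free.

## Alternatives that were turned down

Alternative 1: Ring E is opened at C3''–C4'' and O1''–C2''.
- Disconnection: this leads to the salicylaldehyde 2,4-bis(benzyloxy)-3-{4-[5,7-bis(benzyloxy)-4-oxo-4H-chromen-2-yl]phenoxy}-6-hydroxybenzaldehyde A1, which already holds rings A, B, C and D, and to the sulfoxonium ylide 2-(dimethyloxo-λ6-sulfanylidene)-1-(4-methoxyphenyl)ethan-1-one A2.
- Forward key step: [(C5Me5)RhCl2]2 with AgSbF6 (trivalent rhodium) would use the free phenol of A1 to direct insertion into the formyl C–H bond. The acyl rhodacycle takes up A2 as a carbene with loss of the sulfoxide, migratory insertion makes C3''–C4'', and the 2-hydroxyaryl 1,3-diketone cyclodehydrates to tetra-O-benzylcryptomerin A A3 (the same compound as 21).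
- For it: the plan is highly convergent, A3 is one deprotection from the target, and this annulation is an established type for salicylaldehydes.
- Against it: A1 is a pentasubstituted benzene that already contains the O–C6'' ether. The hard bond is only moved into the preparation of A1, where it must come from arylation of a phenol oxygen flanked by two benzyloxy groups, and where exactly one of three ring D oxygens must stay free. The formyl group to be activated lies between OH and OBn, and the ring C carbonyl of A1 offers the metal a second chelation site.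
- Comparison: on convergence and on the number of steps after the key event this alternative is stronger. The chosen strategy offers instead an ether bond made at sp3 carbon from an unhindered phenol, no precious metal, and a key step whose partners are each three steps from commercial materials.

Alternative 2: Ring D stays aromatic and two ortho bonds to it, C4a''–C4'' and C8a''–O1'', are cut together.
- Disconnection: this gives a trioxygenated benzyne and 3-(4-methoxyphenyl)prop-2-ynoic acid A4. The aryne would be released with CsF from 3,5-bis(benzyloxy)-4-[4-(1,3-dioxolan-2-yl)phenoxy]-2-(trimethylsilyl)phenyl trifluoromethanesulfonate A5.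
- Forward key step: the carboxylate of A4 adds through oxygen to C8a'', the aryl anion at C4a'' attacks the carbonyl, and collapse of the four-membered intermediate moves the acyl group to carbon. The product is 1-{2-hydroxy-4,6-bis(benzyloxy)-5-[4-(1,3-dioxolan-2-yl)phenoxy]phenyl}-3-(4-methoxyphenyl)prop-2-yn-1-one A6; no ring closes.
- For it: the benzyloxy group next to the aryne polarises it so that oxygen adds at the distal carbon C8a'', which is the required sense. The conditions are nearly neutral, and A6 is set up for 6-endo closure to ring E.
- Against it: A5 is a hexasubstituted arene that needs a long linear preparation and again contains the hindered diaryl ether. With carboxylic acids the aryl anion is often simply protonated, which ends at an aryl ester. A6 can also close 5-exo to an aurone. After ring E the masked aldehyde still has to be turned into rings C and A.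
- Comparison: its built-in regiocontrol is as good as that of the chosen route. The chosen strategy offers instead a key step that closes ring D and delivers the whole acacetin half in one operation, without first assembling a crowded aromatic precursor.

Alternative 3: Ring B itself is disconnected, at C2'–C3' and C4'–C5'.
- Disconnection: methyl coumalate A7 serves as an electron-poor diene and 1,3-bis(benzyloxy)-2-(ethynyloxy)-5-[(triisopropylsilyl)oxy]benzene A8 as an electron-rich dienophile.
- Forward key step: inverse-demand cycloaddition joins the CH terminus of A8 to C6 of A7 and the oxygen-bearing alkyne carbon to C3. The bridged lactone then extrudes CO2 to give methyl 4-{2,6-bis(benzyloxy)-4-[(triisopropylsilyl)oxy]phenoxy}benzoate A9.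
- For it: like the chosen route it makes the hindered ether without aryl coupling, because the crowded phenol oxygen only receives a two-carbon unit before ring B is grown on it. The para relation of ester and ether is secure, and A9 has the same ester handle as 15.
- Against it: A9 contains neither pyranone ring. Ring D must still be C-acylated at C4a'' on an electron-rich ring bearing acid-sensitive benzyl ethers, the silyl ether must be removed to free the future O1'', and two separate flavone annulations follow. Aryl ynol ethers are also prone to hydration and to thermal conversion into ketenes at the temperatures such cycloadditions need.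
- Comparison: on the ether problem the two strategies are equal. The chosen one offers instead the formation of ring D rather than ring B, with ring E arriving in the dienophile, so only one flavone annulation remains.

Key step: step 7

Assumption: enol-ether and enaminone double bonds are drawn as single geometric isomers although the geometry has no consequence, and 2',4',6'-trihydroxyacetophenone is used as its dried commercial hydrate.

## Route

Step 1
Reactants: 1 methyl 4-hydroxybenzoate; 2 methyl 2-chloro-3-oxobutanoate (methyl 2-chloroacetoacetate, racemic)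
Product: 3 methyl 2-[4-(methoxycarbonyl)phenoxy]-3-oxobutanoate (racemic)
Conditions: K2CO3, KI (cat.), acetone, reflux
Reagents that add atoms: none
Why: Williamson-type SN2 O-alkylation of the phenoxide at the carbonyl-activated secondary chloride, a standard entry to 2-aryloxyacetoacetates; the phenol is unhindered, so the future O–C6'' ether bond forms without any aryl coupling.

Step 2
Reactants: 3 methyl 2-[4-(methoxycarbonyl)phenoxy]-3-oxobutanoate
Product: 4 methyl 4-{[(2E)-1-methoxy-1-oxo-3-(trimethylsilyloxy)but-2-en-2-yl]oxy}benzoate (E/Z mixture acceptable)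
Conditions: TMSCl, Et3N, toluene, rt
Reagents that add atoms: chlorotrimethylsilane (TMSCl), C[Si](C)(C)Cl
Why: Soft enolisation and O-silylation of the ketone of a β-keto ester, the first stage of the usual preparation of 1,3-bis(silyloxy)dienes; the aryl ester is inert.

Step 3
Reactants: 4 methyl 4-{[(2E)-1-methoxy-1-oxo-3-(trimethylsilyloxy)but-2-en-2-yl]oxy}benzoate
Product: 5 methyl 4-{[1-methoxy-1,3-bis(trimethylsilyloxy)buta-1,3-dien-2-yl]oxy}benzoate (one geometric isomer drawn)
Conditions: LDA, THF, −78 °C; then TMSCl, −78 °C → rt; filtered under argon and used crude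
Reagents that add atoms: chlorotrimethylsilane (TMSCl), C[Si](C)(C)Cl
Why: γ-Deprotonation of the β-silyloxy enoate gives the extended lithium enolate, which is silylated on oxygen to the ketene silyl acetal (second stage of the bis(silyl enol ether) synthesis); the benzoate has no α-hydrogen and the hindered amide should not add to it at −78 °C.

Step 4
Reactants: 6 1-(phenylsulfanyl)propan-2-one
Product: 7 (3Z)-4-(dimethylamino)-3-(phenylsulfanyl)but-3-en-2-one
Conditions: DMF-DMA (1.2 equiv), toluene, 80 °C
Reagents that add atoms: N,N-dimethylformamide dimethyl acetal (DMF-DMA), COC(OC)N(C)C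
Why: Aminomethylenation of an active methylene by an amide acetal; the CH2 flanked by sulfur and carbonyl is far more acidic than the methyl group, so the one-carbon unit should go to the sulfur-bearing carbon.

Step 5
Reactants: 7 (3Z)-4-(dimethylamino)-3-(phenylsulfanyl)but-3-en-2-one; 8 4-methoxybenzoyl chloride
Product: 10 6-(4-methoxyphenyl)-3-(phenylsulfanyl)-4H-pyran-4-one, via diketo enaminone 9 (not isolated)
Conditions: LiHMDS (2.2 equiv), THF, −78 °C; 8, −78 → 0 °C; then 2 M HCl, THF, rt
Reagents that add atoms: none
Why: Claisen-type C-acylation of the kinetic lithium enolate of the methyl ketone, the second equivalent of base taking up the more acidic diketone 9; acid then lets the enol oxygen add to the vinylogous amide carbon and expel dimethylamine, an established γ-pyrone synthesis from enaminones and acid chlorides.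

Step 6
Reactants: 10 6-(4-methoxyphenyl)-3-(phenylsulfanyl)-4H-pyran-4-one
Product: 11 6-(4-methoxyphenyl)-3-(phenylsulfinyl)-4H-pyran-4-one (racemic sulfoxide)
Conditions: mCPBA (1.0 equiv), CH2Cl2, −78 → 0 °C
Reagents that add atoms: 3-chloroperoxybenzoic acid (mCPBA), OOC(=O)c1cccc(Cl)c1
Why: Electrophilic oxidation at sulfur stops at the sulfoxide with one equivalent of peracid at low temperature; the electron-poor pyranone double bonds are not epoxidised, and the sulfoxide has no β-hydrogen through which it could eliminate.

Step 7
Reactants: 5 methyl 4-{[1-methoxy-1,3-bis(trimethylsilyloxy)buta-1,3-dien-2-yl]oxy}benzoate; 11 6-(4-methoxyphenyl)-3-(phenylsulfinyl)-4H-pyran-4-one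
Product: 14 methyl 4-{[5,7-dihydroxy-2-(4-methoxyphenyl)-4-oxo-4H-chromen-6-yl]oxy}benzoate, via sulfinyl cycloadduct 12 (not isolated), via dihydrochromenone ketal 13 (not isolated)
Conditions: 5 (3 equiv, crude), toluene, 0 °C → rt, then 80 °C; then 1 M HCl, THF/MeOH, rt
Reagents that add atoms: none
Why: This is a normal-demand Diels–Alder reaction in which the HOMO of 5 is largest at the CH2 terminus and the LUMO of 11 is largest at the ring CH next to oxygen (future C8a''), the β-carbon of both the ketone and the sulfinyl acceptor, so C8''–C8a'' forms ahead of C4a''–C5'' in an asynchronous (at the limit Michael-then-closure) [4+2] addition that gives 12. The closest known reaction type is the cycloaddition of 1-alkoxy-1,3-bis(silyloxy)butadienes to sulfinyl- or halogen-activated quinones and to chromones carrying an acceptor at C3, with aromatisation in the same pot. Ring D closes by this intermolecular [4+2] process, both new ring bonds coming from one diene and one dienophile; in a stepwise course the second bond would arise by six-membered closure of the α-sulfinyl enolate onto the silyloxy-stabilised cation. The stereocentres of 12 (C4a'', C8a'', C5'' and sulfur) are transient: suprafacial addition places the sulfinyl group and the hydrogen on C8a'' cis, which is the geometry the thermal syn-elimination of benzenesulfenic acid needs to restore C4a''=C8a'' in 13, and none survives in 14. Acid then ionises the mixed ketal at C5'', methanol leaves with a proton from C8'', and hydrolysis of the silyl ethers gives the 5'',7''-diol. The step needs regioselectivity (ether oxygen on C6'' and not C8'') and site selectivity between the two pyranone double bonds; the first follows from pairing the nucleophilic CH2 terminus with C8a'', the second from the fact that only the sulfinyl-bearing double bond is doubly activated while the other carries the aryl group at its β-carbon. Excess diene is used because sulfenic acid and adventitious acid consume it.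

Step 8
Reactants: 14 methyl 4-{[5,7-dihydroxy-2-(4-methoxyphenyl)-4-oxo-4H-chromen-6-yl]oxy}benzoate
Product: 15 methyl 4-{[5,7-bis(benzyloxy)-2-(4-methoxyphenyl)-4-oxo-4H-chromen-6-yl]oxy}benzoate
Conditions: BnBr (3 equiv), K2CO3, n-Bu4NI (cat.), DMF, 70 °C
Reagents that add atoms: benzyl bromide, BrCc1ccccc1
Why: Williamson etherification; the acidic 7''-OH should react first, and excess halide with heating is used to bring in the chelated, flanked 5''-OH; both must be masked so that only the phenol of 18 is acylated in step 11.

Step 9
Reactants: 15 methyl 4-{[5,7-bis(benzyloxy)-2-(4-methoxyphenyl)-4-oxo-4H-chromen-6-yl]oxy}benzoate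
Product: 16 4-{[5,7-bis(benzyloxy)-2-(4-methoxyphenyl)-4-oxo-4H-chromen-6-yl]oxy}benzoic acid
Conditions: LiOH·H2O, THF/MeOH/H2O, 40 °C; then 1 M HCl
Reagents that add atoms: lithium hydroxide, [Li+].[OH-]
Why: Saponification of an aryl methyl ester by acyl–oxygen cleavage; under these mild conditions hydroxide should not open the 2-aryl chromone, which needs hot concentrated alkali.

Step 10
Reactants: 17 1-(2,4,6-trihydroxyphenyl)ethan-1-one (2',4',6'-trihydroxyacetophenone)
Product: 18 1-[2,4-bis(benzyloxy)-6-hydroxyphenyl]ethan-1-one
Conditions: BnBr (2.1 equiv), K2CO3, DMF, rt → 50 °C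
Reagents that add atoms: benzyl bromide, BrCc1ccccc1
Why: Selective Williamson benzylation; once two oxygens are alkylated, the remaining hydroxyl is locked in a hydrogen bond to the acetyl group and is much less nucleophilic, so the reaction should stop at the dibenzyl ether.

Step 11
Reactants: 16 4-{[5,7-bis(benzyloxy)-2-(4-methoxyphenyl)-4-oxo-4H-chromen-6-yl]oxy}benzoic acid; 18 1-[2,4-bis(benzyloxy)-6-hydroxyphenyl]ethan-1-one
Product: 19 2-acetyl-3,5-bis(benzyloxy)phenyl 4-{[5,7-bis(benzyloxy)-2-(4-methoxyphenyl)-4-oxo-4H-chromen-6-yl]oxy}benzoate
Conditions: EDC·HCl, DMAP, CH2Cl2, rt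
Reagents that add atoms: none
Why: Steglich esterification; the acylpyridinium formed from the activated acid should acylate the only free phenol present, giving the substrate for acyl transfer.

Step 12
Reactants: 19 2-acetyl-3,5-bis(benzyloxy)phenyl 4-{[5,7-bis(benzyloxy)-2-(4-methoxyphenyl)-4-oxo-4H-chromen-6-yl]oxy}benzoate
Product: 20 1-[2,4-bis(benzyloxy)-6-hydroxyphenyl]-3-(4-{[5,7-bis(benzyloxy)-2-(4-methoxyphenyl)-4-oxo-4H-chromen-6-yl]oxy}phenyl)propane-1,3-dione
Conditions: KOtBu (3 equiv), THF, 0 °C → rt; then AcOH
Reagents that add atoms: none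
Why: Baker–Venkataraman rearrangement: the acetyl enolate attacks the neighbouring aryl ester through a six-membered transition state and the phenoxide is released, forming the C2–C3 bond of ring C; a hindered, non-nucleophilic alkoxide is chosen to spare ring E.

Step 13
Reactants: 20 1-[2,4-bis(benzyloxy)-6-hydroxyphenyl]-3-(4-{[5,7-bis(benzyloxy)-2-(4-methoxyphenyl)-4-oxo-4H-chromen-6-yl]oxy}phenyl)propane-1,3-dione
Product: 21 5,7-bis(benzyloxy)-6-{4-[5,7-bis(benzyloxy)-4-oxo-4H-chromen-2-yl]phenoxy}-2-(4-methoxyphenyl)-4H-chromen-4-one (tetra-O-benzylcryptomerin A)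
Conditions: p-TsOH·H2O (cat.), toluene, 100 °C, Dean–Stark
Reagents that add atoms: none
Why: Acid-catalysed cyclodehydration of a 2-hydroxyaryl 1,3-diketone: the phenol adds to the distal carbonyl (6-exo-trig) and water is lost, closing ring C; loss of a peri benzyl group here would be harmless, because the next step removes all of them.

Step 14
Reactants: 21 5,7-bis(benzyloxy)-6-{4-[5,7-bis(benzyloxy)-4-oxo-4H-chromen-2-yl]phenoxy}-2-(4-methoxyphenyl)-4H-chromen-4-one
Product: 22 6-[4-(5,7-dihydroxy-4-oxo-4H-chromen-2-yl)phenoxy]-5,7-dihydroxy-2-(4-methoxyphenyl)-4H-chromen-4-one (cryptomerin A)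
Conditions: BCl3 (12 equiv), C6HMe5 (12 equiv), CH2Cl2, −78 → −30 °C; then MeOH
Reagents that add atoms: none
Why: Lewis-acid cleavage of aryl benzyl ethers, with pentamethylbenzene as a non-basic trap for the benzyl cation so that rings A and D are not C-benzylated; the unchelated aryl methyl ether of ring F and the diaryl ether should not be cleaved by BCl3 at this temperature.

## Compound list

1 | methyl 4-hydroxybenzoate | COC(=O)c1ccc(O)cc1 | starting material
2 | methyl 2-chloro-3-oxobutanoate (racemic) | COC(=O)C(Cl)C(C)=O | starting material
3 | methyl 2-[4-(methoxycarbonyl)phenoxy]-3-oxobutanoate (racemic) | COC(=O)C(Oc1ccc(cc1)C(=O)OC)C(C)=O | intermediate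
4 | methyl 4-{[(2E)-1-methoxy-1-oxo-3-(trimethylsilyloxy)but-2-en-2-yl]oxy}benzoate | COC(=O)/C(Oc1ccc(cc1)C(=O)OC)=C(/C)O[Si](C)(C)C | intermediate
5 | methyl 4-{[1-methoxy-1,3-bis(trimethylsilyloxy)buta-1,3-dien-2-yl]oxy}benzoate (one geometric isomer drawn) | C=C(O[Si](C)(C)C)/C(Oc1ccc(cc1)C(=O)OC)=C(/OC)O[Si](C)(C)C | intermediate
6 | 1-(phenylsulfanyl)propan-2-one | CC(=O)CSc1ccccc1 | starting material
7 | (3Z)-4-(dimethylamino)-3-(phenylsulfanyl)but-3-en-2-one | CC(=O)/C(Sc1ccccc1)=C/N(C)C | intermediate
8 | 4-methoxybenzoyl chloride | COc1ccc(cc1)C(Cl)=O | starting material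
9 | (4Z)-5-(dimethylamino)-1-(4-methoxyphenyl)-4-(phenylsulfanyl)pent-4-ene-1,3-dione (formed as its lithium enolate) | COc1ccc(cc1)C(=O)CC(=O)/C(Sc1ccccc1)=C/N(C)C | intermediate
10 | 6-(4-methoxyphenyl)-3-(phenylsulfanyl)-4H-pyran-4-one | COc1ccc(-c2cc(=O)c(Sc3ccccc3)co2)cc1 | intermediate
11 | 6-(4-methoxyphenyl)-3-(phenylsulfinyl)-4H-pyran-4-one (racemic sulfoxide) | COc1ccc(-c2cc(=O)c(S(=O)c3ccccc3)co2)cc1 | intermediate
12 | methyl 4-{[5-methoxy-2-(4-methoxyphenyl)-4-oxo-4a-(phenylsulfinyl)-5,7-bis(trimethylsilyloxy)-4a,5,8,8a-tetrahydro-4H-chromen-6-yl]oxy}benzoate (racemic; cis ring fusion with the sulfinyl group and H-8a on the same face; mixture at sulfur and C5) | COc1ccc(cc1)C2=CC(=O)[C@]3(S(=O)c4ccccc4)[C@H](O2)CC(O[Si](C)(C)C)=C(Oc5ccc(cc5)C(=O)OC)C3(OC)O[Si](C)(C)C | intermediate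
13 | methyl 4-{[5-methoxy-2-(4-methoxyphenyl)-4-oxo-5,7-bis(trimethylsilyloxy)-5,8-dihydro-4H-chromen-6-yl]oxy}benzoate (racemic) | COc1ccc(cc1)C2=CC(=O)C3=C(O2)CC(O[Si](C)(C)C)=C(Oc4ccc(cc4)C(=O)OC)C3(OC)O[Si](C)(C)C | intermediate
14 | methyl 4-{[5,7-dihydroxy-2-(4-methoxyphenyl)-4-oxo-4H-chromen-6-yl]oxy}benzoate | COC(=O)c1ccc(Oc2c(O)cc3oc(-c4ccc(OC)cc4)cc(=O)c3c2O)cc1 | intermediate
15 | methyl 4-{[5,7-bis(benzyloxy)-2-(4-methoxyphenyl)-4-oxo-4H-chromen-6-yl]oxy}benzoate | COC(=O)c1ccc(Oc2c(OCc3ccccc3)cc3oc(-c4ccc(OC)cc4)cc(=O)c3c2OCc5ccccc5)cc1 | intermediate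
16 | 4-{[5,7-bis(benzyloxy)-2-(4-methoxyphenyl)-4-oxo-4H-chromen-6-yl]oxy}benzoic acid | OC(=O)c1ccc(Oc2c(OCc3ccccc3)cc3oc(-c4ccc(OC)cc4)cc(=O)c3c2OCc5ccccc5)cc1 | intermediate
17 | 1-(2,4,6-trihydroxyphenyl)ethan-1-one | CC(=O)c1c(O)cc(O)cc1O | starting material
18 | 1-[2,4-bis(benzyloxy)-6-hydroxyphenyl]ethan-1-one | CC(=O)c1c(O)cc(OCc2ccccc2)cc1OCc1ccccc1 | intermediate
19 | 2-acetyl-3,5-bis(benzyloxy)phenyl 4-{[5,7-bis(benzyloxy)-2-(4-methoxyphenyl)-4-oxo-4H-chromen-6-yl]oxy}benzoate | CC(=O)c1c(OC(=O)c2ccc(Oc3c(OCc4ccccc4)cc5oc(-c6ccc(OC)cc6)cc(=O)c5c3OCc7ccccc7)cc2)cc(OCc8ccccc8)cc1OCc9ccccc9 | intermediate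
20 | 1-[2,4-bis(benzyloxy)-6-hydroxyphenyl]-3-(4-{[5,7-bis(benzyloxy)-2-(4-methoxyphenyl)-4-oxo-4H-chromen-6-yl]oxy}phenyl)propane-1,3-dione | O=C(CC(=O)c1ccc(Oc2c(OCc3ccccc3)cc4oc(-c5ccc(OC)cc5)cc(=O)c4c2OCc6ccccc6)cc1)c7c(O)cc(OCc8ccccc8)cc7OCc9ccccc9 | intermediate
21 | 5,7-bis(benzyloxy)-6-{4-[5,7-bis(benzyloxy)-4-oxo-4H-chromen-2-yl]phenoxy}-2-(4-methoxyphenyl)-4H-chromen-4-one | COc1ccc(-c2cc(=O)c3c(OCc4ccccc4)c(Oc4ccc(-c5cc(=O)c6c(OCc7ccccc7)cc(OCc7ccccc7)cc6o5)cc4)c(OCc4ccccc4)cc3o2)cc1 | intermediate
22 | cryptomerin A, 6-[4-(5,7-dihydroxy-4-oxo-4H-chromen-2-yl)phenoxy]-5,7-dihydroxy-2-(4-methoxyphenyl)-4H-chromen-4-one | COc1ccc(-c2cc(=O)c3c(O)c(Oc4ccc(-c5cc(=O)c6c(O)cc(O)cc6o5)cc4)c(O)cc3o2)cc1 | target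

## Step count and least certain steps

Total: 14 steps. Longest linear sequence: 10 steps (1 → 3 → 4 → 5 → 14 → 15 → 16 → 19 → 20 → 21 → 22; the branch from 6 through 7, 10 and 11 is equally long).

Step 7 (key step). The aromatic character of the 4-pyranone may make it a sluggish dienophile. If the first bond forms well ahead of the second, the α-sulfinyl enolate may expel the ring oxygen and open ring E faster than it closes ring D. The diene may also be protodesilylated by the sulfenic acid set free, and aromatisation may lose silanol in place of methanol, leaving a 5''-methyl ether. The fallback takes ring D from the aromatic pool and sets out from 18.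
- Elbs persulfate oxidation (K2S2O8, aqueous NaOH/pyridine) should hydroxylate para to the free phenol, first as potassium 3-acetyl-2,6-bis(benzyloxy)-4-hydroxyphenyl sulfate F1.
- Dilute HCl hydrolyses this to 1-[2,4-bis(benzyloxy)-3,6-dihydroxyphenyl]ethan-1-one F2.
- The non-chelated phenoxide of F2 is arylated with methyl 4-fluorobenzoate (Cs2CO3, DMSO, 110 °C, argon; SNAr) to methyl 4-[3-acetyl-2,6-bis(benzyloxy)-4-hydroxyphenoxy]benzoate F3.
- C-acylation of the lithium dianion of F3 (LiHMDS, THF, −78 °C) with 8 gives methyl 4-{2,6-bis(benzyloxy)-4-hydroxy-3-[3-(4-methoxyphenyl)-3-oxopropanoyl]phenoxy}benzoate F4.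
- Acid-catalysed cyclodehydration of F4 comes back to the route at 15.

This path accepts the slow ether formation at a doubly flanked phenol that the main route avoids.

Step 3. The amide base may attack the aryl ester, or the lithium dienolate may condense with it, and the bis(silyl) diene may hydrolyse during handling, so that 5 reaches the key step impure. The fallback sets out from 3 and avoids amide base and lithium enolates altogether: twofold soft enolisation with TMSOTf (2.2 equiv) and Et3N in Et2O at 0 °C silylates both carbonyl sites in one operation and comes back to the route at 5. No new compound arises (F0).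

Step 5. O-acylation or double acylation of the enolate, or proton transfer between product and enolate, may leave 7 unconsumed. The fallback builds the carbon chain in the opposite order by dianion chemistry and sets out from 6.
- The dianion of 6 (LDA, 2.1 equiv, THF) is acylated at its methyl terminus with methyl 4-methoxybenzoate to give 1-(4-methoxyphenyl)-4-(phenylsulfanyl)butane-1,3-dione F5.
- The dianion of F5 (LDA, 2.2 equiv) is formylated at the sulfur-bearing terminal carbon with ethyl formate to give 5-(4-methoxyphenyl)-3,5-dioxo-2-(phenylsulfanyl)pentanal F6.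
- Without isolation F6 is cyclodehydrated by acid, and the fallback comes back to the route at 10.

Step 12. Intermolecular cleavage of the hindered aryl ester by alkoxide or traces of hydroxide may return 16 and 18 in place of the intramolecular acyl transfer. The fallback skips the O-acyl intermediate and sets out from 16 and 18. Acid 16 is converted with oxalyl chloride and catalytic DMF into 4-{[5,7-bis(benzyloxy)-2-(4-methoxyphenyl)-4-oxo-4H-chromen-6-yl]oxy}benzoyl chloride F7. F7 is added at −78 °C to the lithium dianion of 18 (LiHMDS, 3 equiv, THF), and direct C-acylation of the enolate comes back to the route at 20.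

Step 14. Benzyl cations may be transferred to the electron-rich carbons C6, C8 and C8'' before the scavenger traps them, cleavage of the four ethers may be incomplete, or the ring F methyl ether may be lost slowly if the mixture warms. The fallback sets out from 21 and replaces Lewis-acid cleavage by catalytic hydrogenolysis (H2, 1 atm, Pd/C, THF/MeOH, rt), stopped before the chromone double bonds are reduced; it comes back to the route at 22. No new compound arises (F0).

## Further compounds

F1 | step 7 | potassium 3-acetyl-2,6-bis(benzyloxy)-4-hydroxyphenyl sulfate | [K+].CC(=O)c1c(O)cc(OCc2ccccc2)c(OS([O-])(=O)=O)c1OCc1ccccc1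
F2 | step 7 | 1-[2,4-bis(benzyloxy)-3,6-dihydroxyphenyl]ethan-1-one | CC(=O)c1c(O)cc(OCc2ccccc2)c(O)c1OCc1ccccc1
F3 | step 7 | methyl 4-[3-acetyl-2,6-bis(benzyloxy)-4-hydroxyphenoxy]benzoate | CC(=O)c1c(O)cc(OCc2ccccc2)c(Oc2ccc(cc2)C(=O)OC)c1OCc1ccccc1
F4 | step 7 | methyl 4-{2,6-bis(benzyloxy)-4-hydroxy-3-[3-(4-methoxyphenyl)-3-oxopropanoyl]phenoxy}benzoate | COc1ccc(cc1)C(=O)CC(=O)c1c(O)cc(OCc2ccccc2)c(Oc2ccc(cc2)C(=O)OC)c1OCc1ccccc1
F0 | step 3 | none | none
F5 | step 5 | 1-(4-methoxyphenyl)-4-(phenylsulfanyl)butane-1,3-dione | COc1ccc(cc1)C(=O)CC(=O)CSc1ccccc1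
F6 | step 5 | 5-(4-methoxyphenyl)-3,5-dioxo-2-(phenylsulfanyl)pentanal | COc1ccc(cc1)C(=O)CC(=O)C(Sc1ccccc1)C=O
F7 | step 12 | 4-{[5,7-bis(benzyloxy)-2-(4-methoxyphenyl)-4-oxo-4H-chromen-6-yl]oxy}benzoyl chloride | ClC(=O)c1ccc(Oc2c(OCc3ccccc3)cc3oc(-c4ccc(OC)cc4)cc(=O)c3c2OCc5ccccc5)cc1
F0 | step 14 | none | none
A1 | alternative 1 | 2,4-bis(benzyloxy)-3-{4-[5,7-bis(benzyloxy)-4-oxo-4H-chromen-2-yl]phenoxy}-6-hydroxybenzaldehyde | O=Cc1c(O)cc(OCc2ccccc2)c(Oc2ccc(cc2)-c2cc(=O)c3c(OCc4ccccc4)cc(OCc4ccccc4)cc3o2)c1OCc1ccccc1
A2 | alternative 1 | 2-(dimethyloxo-λ6-sulfanylidene)-1-(4-methoxyphenyl)ethan-1-one | COc1ccc(cc1)C(=O)C=S(C)(C)=O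
A3 | alternative 1 | tetra-O-benzylcryptomerin A (identical with 21) | COc1ccc(-c2cc(=O)c3c(OCc4ccccc4)c(Oc4ccc(-c5cc(=O)c6c(OCc7ccccc7)cc(OCc7ccccc7)cc6o5)cc4)c(OCc4ccccc4)cc3o2)cc1
A4 | alternative 2 | 3-(4-methoxyphenyl)prop-2-ynoic acid | COc1ccc(cc1)C#CC(O)=O
A5 | alternative 2 | 3,5-bis(benzyloxy)-4-[4-(1,3-dioxolan-2-yl)phenoxy]-2-(trimethylsilyl)phenyl trifluoromethanesulfonate | C[Si](C)(C)c1c(OS(=O)(=O)C(F)(F)F)cc(OCc2ccccc2)c(Oc2ccc(cc2)C2OCCO2)c1OCc1ccccc1
A6 | alternative 2 | 1-{2-hydroxy-4,6-bis(benzyloxy)-5-[4-(1,3-dioxolan-2-yl)phenoxy]phenyl}-3-(4-methoxyphenyl)prop-2-yn-1-one | COc1ccc(C#CC(=O)c2c(O)cc(OCc3ccccc3)c(Oc3ccc(C4OCCO4)cc3)c2OCc2ccccc2)cc1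
A7 | alternative 3 | methyl coumalate (methyl 2-oxo-2H-pyran-5-carboxylate) | COC(=O)c1ccc(=O)oc1
A8 | alternative 3 | 1,3-bis(benzyloxy)-2-(ethynyloxy)-5-[(triisopropylsilyl)oxy]benzene | C#COc1c(OCc2ccccc2)cc(O[Si](C(C)C)(C(C)C)C(C)C)cc1OCc1ccccc1
A9 | alternative 3 | methyl 4-{2,6-bis(benzyloxy)-4-[(triisopropylsilyl)oxy]phenoxy}benzoate | COC(=O)c1ccc(Oc2c(OCc3ccccc3)cc(O[Si](C(C)C)(C(C)C)C(C)C)cc2OCc2ccccc2)cc1
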